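**Plan**
- Retrosynthesis: the four isopropyl ethers on O5, O7, O5'' and O7'' come off last. Before that, C4–C4a is cut in both flavone units at once, which opens both rings C and gives a biaryl bis[(Z)-3-aryloxy-3-(4-methoxyphenyl)acrylic acid]. Then the two O1–C2 bonds are cut (phenol plus arylpropiolate), and finally the C6–C8'' biaryl bond (Suzuki–Miyaura).
- Enabling feature: both rings A are phloroglucinol rings, so C4a (ortho to O1, ortho and para to two further oxygens) is strongly nucleophilic. It is also the only carbon that can close a six-membered ring: in the 6-linked unit 1 the two carbons ortho to O1 are equivalent CH groups, and in the 8-linked unit 2 the second ortho carbon is the quaternary biaryl carbon C8.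
- Forward: both rings A are made from 1,3-diisopropoxybenzene and joined first; rings B arrive intact with the propiolate when O1–C2 is formed; the two rings C close together in step 10.
- Stereochemistry: the target has no stereocentre; the Z alkenes arise by anti addition and disappear on ring closure; the C6–C8'' axis is not controlled.

Key step: step 10

Remark: the target is given without a descriptor for the C6–C8'' axis, so the biaryl is made in racemic form.
Remark: the oxa-Michael adducts and the acids derived from them are drawn as the Z,Z isomers expected from anti addition; any E isomer is carried forward, because the acid medium of the ring closure interconverts the isomers.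

**Step 1**
Reactants: 1 1,3-diisopropoxybenzene
Product: 4 (2,6-diisopropoxyphenyl)boronic acid, via aryllithium 2 (not isolated), via lithium aryltrimethoxyborate 3 (not isolated)
Conditions: n-BuLi, THF, 0 °C → rt; B(OMe)3, −78 °C → rt; 1 M HCl
Reagents that add atoms: trimethyl borate, COB(OC)OC; water, O
Why: Directed ortho-metalation removes the proton at C2 between the two isopropoxy groups (the standard lithiation of 1,3-dialkoxybenzenes), and borate trapping followed by acidic hydrolysis should give the boronic acid.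

**Step 2**
Reactants: 1 1,3-diisopropoxybenzene
Product: 6 3,5-diisopropoxyphenol, via arylboronate 5 (not isolated)
Conditions: HBpin (pinacolborane), [Ir(OMe)(cod)]2 (cat.), dtbpy (4,4'-di-tert-butyl-2,2'-bipyridine, cat.), THF, 80 °C; then NaOH, aq. H2O2, 0 °C → rt
Reagents that add atoms: hydrogen peroxide, OO
Why: Iridium-catalysed aromatic C–H borylation is sterically controlled and should occur only at C5, the one C–H without an ortho substituent, and oxidation of the C–B bond then gives the phenol (one-pot borylation–oxidation).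

**Step 3**
Reactants: 6 3,5-diisopropoxyphenol
Product: 7 1,3-diisopropoxy-5-(methoxymethoxy)benzene
Conditions: MOMCl, iPr2NEt, CH2Cl2, 0 °C → rt
Reagents that add atoms: chloromethyl methyl ether, COCCl
Why: O-alkylation of the phenol (Williamson-type) installs a methoxymethyl acetal that directs the next lithiation and can later be removed by mild acid without touching isopropyl ethers.

**Step 4**
Reactants: 7 1,3-diisopropoxy-5-(methoxymethoxy)benzene
Product: 9 2-iodo-1,5-diisopropoxy-3-(methoxymethoxy)benzene, via aryllithium 8 (not isolated)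
Conditions: n-BuLi, THF, 0 °C → rt; I2, THF, −78 °C → rt
Reagents that add atoms: iodine, II
Why: Directed ortho-metalation, in which the chelating OMOM group steers lithiation to the C–H between OMOM and O-iPr rather than the one between two O-iPr groups, followed by iodine quench of the aryllithium.

**Step 5**
Reactants: 4 (2,6-diisopropoxyphenyl)boronic acid; 9 2-iodo-1,5-diisopropoxy-3-(methoxymethoxy)benzene
Product: 10 2,2',4,6'-tetraisopropoxy-6-(methoxymethoxy)-1,1'-biphenyl
Conditions: Pd(OAc)2 (5 mol%), SPhos (2-dicyclohexylphosphino-2',6'-dimethoxybiphenyl, 10 mol%), K3PO4, toluene/H2O 10:1, 100 °C; 4 in excess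
Reagents that add atoms: none
Why: Suzuki–Miyaura coupling with a dialkylbiarylphosphine ligand of the kind used for tetra-ortho-substituted biaryls; all four ortho groups are alkoxy groups, which are small at the atom attached to the ring, and this bond becomes C6–C8'' of the target.

**Step 6**
Reactants: 10 2,2',4,6'-tetraisopropoxy-6-(methoxymethoxy)-1,1'-biphenyl
Product: 12 3,5-diisopropoxy-4-[2,4-diisopropoxy-6-(methoxymethoxy)phenyl]phenol, via biaryl boronate 11 (not isolated)
Conditions: HBpin, [Ir(OMe)(cod)]2 (cat.), dtbpy (cat.), THF, 80 °C; then NaOH, aq. H2O2, 0 °C → rt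
Reagents that add atoms: hydrogen peroxide, OO
Why: Sterically controlled iridium-catalysed C–H borylation should take place only at C4' of the 2,6-diisopropoxyphenyl ring (every other aromatic C–H has an ortho oxygen substituent), and oxidation of the boronate gives the phenol oxygen that becomes O1 of unit 1.

**Step 7**
Reactants: 12 3,5-diisopropoxy-4-[2,4-diisopropoxy-6-(methoxymethoxy)phenyl]phenol
Product: 13 2',4,6,6'-tetraisopropoxy-[1,1'-biphenyl]-2,4'-diol
Conditions: 3 M HCl, MeOH/THF, 40 °C
Reagents that add atoms: none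
Why: Acid-catalysed acetal exchange removes the methoxymethyl group as dimethoxymethane (methanol also scavenges the formaldehyde equivalent), while isopropyl aryl ethers are stable to dilute acid; the freed 2-OH becomes O1 of unit 2.

**Step 8**
Reactants: 13 2',4,6,6'-tetraisopropoxy-[1,1'-biphenyl]-2,4'-diol; 14 methyl 3-(4-methoxyphenyl)propiolate (3 equiv)
Product: 15 dimethyl (2Z,2'Z)-3,3'-[(2',4,6,6'-tetraisopropoxy-[1,1'-biphenyl]-2,4'-diyl)bis(oxy)]bis[3-(4-methoxyphenyl)acrylate]
Conditions: Cs2CO3 (0.5 equiv), DMF, 80 °C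
Reagents that add atoms: none
Why: Base-mediated oxa-Michael addition of both phenoxides to the β-carbon of the ynoate (the Ruhemann route to β-aryloxycinnamates) forms the two O1–C2 bonds, and anti addition places the aryloxy group cis to the ester (Z).

**Step 9**
Reactants: 15 dimethyl (2Z,2'Z)-3,3'-[(2',4,6,6'-tetraisopropoxy-[1,1'-biphenyl]-2,4'-diyl)bis(oxy)]bis[3-(4-methoxyphenyl)acrylate]
Product: 17 (2Z,2'Z)-3,3'-[(2',4,6,6'-tetraisopropoxy-[1,1'-biphenyl]-2,4'-diyl)bis(oxy)]bis[3-(4-methoxyphenyl)acrylic acid], via dilithium dicarboxylate 16 (not isolated)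
Conditions: LiOH, THF/MeOH/H2O, 40 °C; then 1 M HCl to pH 3, 0 °C
Reagents that add atoms: lithium hydroxide, [Li+].[OH-]
Why: Ester saponification by acyl substitution; the β-aryloxyacrylate (vinylogous carbonate) linkage tolerates hydroxide, and cold, brief acidification avoids hydrolysis of the enol ether.

**Step 10**
Reactants: 17 (2Z,2'Z)-3,3'-[(2',4,6,6'-tetraisopropoxy-[1,1'-biphenyl]-2,4'-diyl)bis(oxy)]bis[3-(4-methoxyphenyl)acrylic acid]
Product: 19 5,7-diisopropoxy-6-[5,7-diisopropoxy-2-(4-methoxyphenyl)-4-oxo-4H-chromen-8-yl]-2-(4-methoxyphenyl)-4H-chromen-4-one, via bis(mixed anhydride) 18 (not isolated)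
Conditions: (CF3CO)2O, CF3CO2H, CH2Cl2, 0 °C → rt
Reagents that add atoms: none
Why: (CF3CO)2O converts each carboxylic acid into the mixed anhydride 18, whose acylium-like carbonyl is attacked by C4a of the adjacent ring A, and loss of a proton and of CF3CO2H restores aromaticity and leaves the C4 ketone, so both C4–C4a bonds and both rings C form in one operation. The closest known reactions are the Ruhemann flavone synthesis (acid-induced cyclisation of β-aryloxycinnamic acids) and the (CF3CO)2O-mediated closure of 2-aryloxybenzoic acids bearing alkoxy-rich rings to xanthones. Each ring C closes as a six-membered ring by intramolecular Friedel–Crafts acylation, the chain C8a–O1–C2=C3–C4 delivering the acyl carbon to C4a. No stereocentre is formed; the Z geometry holds the acid next to ring A, and an E isomer should equilibrate in CF3CO2H by protonation at C3 to the oxocarbenium ion stabilised by O1 and the anisyl group. Two selectivities are needed: the site on ring A is fixed by connectivity (two equivalent CH carbons ortho to O1 in unit 1, and in unit 2 the other ortho carbon is the biaryl carbon C8), and closure onto the anisyl ring to an indenone is disfavoured because its ortho carbon is meta to the methoxy group whereas C4a is ortho and para to two isopropoxy groups. The isopropyl ethers should survive this medium and keep O5 and O5'' capped, so no ring opening and reclosure can scramble the 6,8'' linkage.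

**Step 11**
Reactants: 19 5,7-diisopropoxy-6-[5,7-diisopropoxy-2-(4-methoxyphenyl)-4-oxo-4H-chromen-8-yl]-2-(4-methoxyphenyl)-4H-chromen-4-one
Product: 21 5,7-dihydroxy-6-[5,7-dihydroxy-2-(4-methoxyphenyl)-4-oxo-4H-chromen-8-yl]-2-(4-methoxyphenyl)-4H-chromen-4-one, via tetrakis(dichloroboryl) ether 20 (not isolated)
Conditions: BCl3, CH2Cl2, −78 → 0 °C; then H2O
Reagents that add atoms: none
Why: Lewis-acid dealkylation in which BCl3 cleaves secondary (isopropyl) aryl ethers, helped at O5 and O5'' by chelation to the C4 carbonyls, much faster than unchelated methyl aryl ethers, so the two 4'-methoxy groups should remain.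

**Compound list**
1 | 1,3-diisopropoxybenzene | CC(C)Oc1cccc(OC(C)C)c1 | starting material
2 | (2,6-diisopropoxyphenyl)lithium | [Li]c1c(OC(C)C)cccc1OC(C)C | intermediate (not isolated)
3 | lithium (2,6-diisopropoxyphenyl)trimethoxyborate | [Li+].CO[B-](OC)(OC)c1c(OC(C)C)cccc1OC(C)C | intermediate (not isolated)
4 | (2,6-diisopropoxyphenyl)boronic acid | OB(O)c1c(OC(C)C)cccc1OC(C)C | intermediate
5 | 2-(3,5-diisopropoxyphenyl)-4,4,5,5-tetramethyl-1,3,2-dioxaborolane | CC(C)Oc1cc(OC(C)C)cc(B2OC(C)(C)C(C)(C)O2)c1 | intermediate (not isolated)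
6 | 3,5-diisopropoxyphenol | CC(C)Oc1cc(O)cc(OC(C)C)c1 | intermediate
7 | 1,3-diisopropoxy-5-(methoxymethoxy)benzene | COCOc1cc(OC(C)C)cc(OC(C)C)c1 | intermediate
8 | [2,4-diisopropoxy-6-(methoxymethoxy)phenyl]lithium | [Li]c1c(OCOC)cc(OC(C)C)cc1OC(C)C | intermediate (not isolated)
9 | 2-iodo-1,5-diisopropoxy-3-(methoxymethoxy)benzene | COCOc1cc(OC(C)C)cc(OC(C)C)c1I | intermediate
10 | 2,2',4,6'-tetraisopropoxy-6-(methoxymethoxy)-1,1'-biphenyl | COCOc1cc(OC(C)C)cc(OC(C)C)c1-c1c(OC(C)C)cccc1OC(C)C | intermediate
11 | 2-{3,5-diisopropoxy-4-[2,4-diisopropoxy-6-(methoxymethoxy)phenyl]phenyl}-4,4,5,5-tetramethyl-1,3,2-dioxaborolane | COCOc1cc(OC(C)C)cc(OC(C)C)c1-c1c(OC(C)C)cc(B2OC(C)(C)C(C)(C)O2)cc1OC(C)C | intermediate (not isolated)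
12 | 3,5-diisopropoxy-4-[2,4-diisopropoxy-6-(methoxymethoxy)phenyl]phenol | COCOc1cc(OC(C)C)cc(OC(C)C)c1-c1c(OC(C)C)cc(O)cc1OC(C)C | intermediate
13 | 2',4,6,6'-tetraisopropoxy-[1,1'-biphenyl]-2,4'-diol (the ring with 4'-OH becomes ring A of unit 1, the ring with 2-OH becomes ring A of unit 2) | CC(C)Oc1cc(O)cc(OC(C)C)c1-c1c(O)cc(OC(C)C)cc1OC(C)C | intermediate
14 | methyl 3-(4-methoxyphenyl)propiolate | COC(=O)C#Cc1ccc(OC)cc1 | starting material
15 | dimethyl (2Z,2'Z)-3,3'-[(2',4,6,6'-tetraisopropoxy-[1,1'-biphenyl]-2,4'-diyl)bis(oxy)]bis[3-(4-methoxyphenyl)acrylate] | CC(C)Oc1cc(O/C(=C\C(=O)OC)c2ccc(OC)cc2)cc(OC(C)C)c1-c1c(O/C(=C\C(=O)OC)c2ccc(OC)cc2)cc(OC(C)C)cc1OC(C)C | intermediate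
16 | dilithium salt of diacid 17 | CC(C)Oc1cc(O/C(=C\C(=O)[O-])c2ccc(OC)cc2)cc(OC(C)C)c1-c1c(O/C(=C\C(=O)[O-])c2ccc(OC)cc2)cc(OC(C)C)cc1OC(C)C.[Li+].[Li+] | intermediate (not isolated)
17 | (2Z,2'Z)-3,3'-[(2',4,6,6'-tetraisopropoxy-[1,1'-biphenyl]-2,4'-diyl)bis(oxy)]bis[3-(4-methoxyphenyl)acrylic acid] | CC(C)Oc1cc(O/C(=C\C(=O)O)c2ccc(OC)cc2)cc(OC(C)C)c1-c1c(O/C(=C\C(=O)O)c2ccc(OC)cc2)cc(OC(C)C)cc1OC(C)C | intermediate
18 | bis(trifluoroacetic) mixed anhydride of diacid 17 | CC(C)Oc1cc(O/C(=C\C(=O)OC(=O)C(F)(F)F)c2ccc(OC)cc2)cc(OC(C)C)c1-c1c(O/C(=C\C(=O)OC(=O)C(F)(F)F)c2ccc(OC)cc2)cc(OC(C)C)cc1OC(C)C | intermediate (not isolated)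
19 | 5,7-diisopropoxy-6-[5,7-diisopropoxy-2-(4-methoxyphenyl)-4-oxo-4H-chromen-8-yl]-2-(4-methoxyphenyl)-4H-chromen-4-one (5,7,5'',7''-tetraisopropyl ether of the target) | COc1ccc(-c2cc(=O)c3c(OC(C)C)c(-c4c(OC(C)C)cc(OC(C)C)c5c(=O)cc(-c6ccc(OC)cc6)oc45)c(OC(C)C)cc3o2)cc1 | intermediate
20 | 5,7,5'',7''-tetrakis(dichloroboryl) ether of the target (simplest formulation of the boron aryloxide) | COc1ccc(-c2cc(=O)c3c(OB(Cl)Cl)c(-c4c(OB(Cl)Cl)cc(OB(Cl)Cl)c5c(=O)cc(-c6ccc(OC)cc6)oc45)c(OB(Cl)Cl)cc3o2)cc1 | intermediate (not isolated)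
21 | 5,7-dihydroxy-6-[5,7-dihydroxy-2-(4-methoxyphenyl)-4-oxo-4H-chromen-8-yl]-2-(4-methoxyphenyl)-4H-chromen-4-one (CNP0226117.0) | COc1ccc(-c2cc(=O)c3c(O)c(-c4c(O)cc(O)c5c(=O)cc(-c6ccc(OC)cc6)oc45)c(O)cc3o2)cc1 | target

**Step count**
Total: 11 steps. Longest linear sequence: 10 steps (1 → 6 → 7 → 9 → 10 → 12 → 13 → 15 → 17 → 19 → 21); step 1 is a one-step branch.

**Steps most likely to fail**

Step 5 (biaryl coupling). Transmetalation and reductive elimination at a palladium centre carrying two 2,6-dioxygenated aryl groups may be slow, so that protodeboronation of 4 and hydrodeiodination of 9 consume the partners before the biaryl forms. The fallback sets out from 1 and 7 and returns at 10; it reverses the polarity and uses a Negishi coupling. Aryllithium 2, generated from 1 as in step 1, is quenched with I2 to give 2-iodo-1,3-diisopropoxybenzene F1. Aryllithium 8, generated from 7 as in step 4, is transmetalated with ZnCl2 to chloro[2,4-diisopropoxy-6-(methoxymethoxy)phenyl]zinc F2. F1 and F2 are then coupled with Pd2(dba)3 and RuPhos (2-dicyclohexylphosphino-2',6'-diisopropoxybiphenyl) in THF/NMP at 70–100 °C to give 10. The organozinc transmetalates without base or water, which removes the protodeboronation pathway.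

Step 8 (double oxa-Michael addition). Addition of the phenoxide ortho to the biaryl axis to an ynoate β-carbon deactivated by the 4-methoxyphenyl group may stall after the unhindered 4'-phenoxide has reacted, while the ynoate oligomerises under base. The fallback sets out from 13 and 14 and returns at 15; it forms the O1–C2 bonds by copper-catalysed O-vinylation. Compound 14 is hydroiodinated (NaI, CH3CO2H, 80 °C, anti addition) to methyl (Z)-3-iodo-3-(4-methoxyphenyl)acrylate F3. Diol 13 is then coupled with F3 (CuI cat., N,N-dimethylglycine, Cs2CO3, dioxane, 90 °C) in an Ullmann-type C–O coupling that keeps the alkene geometry and gives 15.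

Step 10 (key ring closure). An E isomer that fails to equilibrate may acylate its anisyl ring to an indenone, the second closure may stall at the mono-flavone, or the free ring-A positions may be trifluoroacetylated. The fallback sets out from 13 and returns at 19; it builds rings C in the opposite order (C4–C4a first, O1–C2 last) through chalcones. Diol 13 is C-acetylated ortho to each hydroxyl (Ac2O, BF3·OEt2, 60 °C, Fries-type acylation) to give 1,1'-(2,4'-dihydroxy-2',4,6,6'-tetraisopropoxy-[1,1'-biphenyl]-3,3'-diyl)di(ethan-1-one) F4. Claisen–Schmidt condensation of F4 with 4-methoxybenzaldehyde (KOH, EtOH, rt) gives the corresponding bis[(E)-3-(4-methoxyphenyl)prop-2-en-1-one] (bis-2'-hydroxychalcone) F5. Oxidative cyclisation of F5 (I2 cat., DMSO, 130 °C) gives 19.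

**Further compounds**
F1 | step 5 | 2-iodo-1,3-diisopropoxybenzene | CC(C)Oc1cccc(OC(C)C)c1I
F2 | step 5 | chloro[2,4-diisopropoxy-6-(methoxymethoxy)phenyl]zinc | Cl[Zn]c1c(OCOC)cc(OC(C)C)cc1OC(C)C
F3 | step 8 | methyl (Z)-3-iodo-3-(4-methoxyphenyl)acrylate | COC(=O)/C=C(\I)c1ccc(OC)cc1
F4 | step 10 | 1,1'-(2,4'-dihydroxy-2',4,6,6'-tetraisopropoxy-[1,1'-biphenyl]-3,3'-diyl)di(ethan-1-one) | CC(=O)c1c(O)cc(OC(C)C)c(-c2c(O)c(C(C)=O)c(OC(C)C)cc2OC(C)C)c1OC(C)C
F5 | step 10 | (2E,2'E)-1,1'-(2,4'-dihydroxy-2',4,6,6'-tetraisopropoxy-[1,1'-biphenyl]-3,3'-diyl)bis[3-(4-methoxyphenyl)prop-2-en-1-one] | COc1ccc(/C=C/C(=O)c2c(O)cc(OC(C)C)c(-c3c(O)c(C(=O)/C=C/c4ccc(OC)cc4)c(OC(C)C)cc3OC(C)C)c2OC(C)C)cc1
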